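## Retrosynthetic overview

1. Numbering (tricyclo[5.4.0.0^2,8]undecane): cyclobutane C1–C2–C8–C7; cyclohexanone C1–C11(=O)–C10–C9(Me)–C8–C7; cycloheptane C1–C2(Me)–C3(OH)–C4(O-acyl)–C5(OAng)–C6(Me2)–C7. The fifteen skeletal carbons are one folded 3,7,11-trimethyldodecane (farnesane) chain, with C7 as the chain's C1 and C6 as its C11.
2. Last: C4 (R)-2-methylbutanoate and C5 angelate; the 3,4-cis-diol comes from dihydroxylation of C3=C4 anti to C5–O; the C11 ketone comes from a silyl ether.
3. Seven-membered ring second: bond C6–C7 by hydrogen-atom-transfer radical closure of an isopropenyl group onto the tosylhydrazone of the cyclobutanone, with loss of N2 (C7=O becomes C7–H, C6 becomes quaternary).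
4. Key: cyclobutane and cyclohexane together, bonds C7–C1 and C8–C2, by a crossed intramolecular ketene–diene [2+2] of an acyclic (E,Z)-dienyl acid; C1, C2 and C8 are relayed from C9 (chiral pool) and C11 (catalysis).
5. The acyclic acid comes from methyl hydrogen (R)-3-methylglutarate (C7–C11), a propynyl unit (C1, C2, C2-Me) and a methacrolein-derived alkyne (C3–C6) by Sonogashira coupling and Z-selective semireduction.

Key step: step 10

Assumptions: the skeleton numbering above is used for all cyclic intermediates; 1 and 32 are taken as commercial single enantiomers; the ligand antipode written in step 5 is the one expected by analogy to give (S)-12, and its mirror image would be used if the first run showed the opposite sense.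

## Route

Step 1
Reactants: 1 methyl hydrogen (R)-3-methylglutarate; 2 tributyl(prop-1-yn-1-yl)stannane
Product: 4 methyl (3R)-3-methyl-5-oxooct-6-ynoate, via acid chloride 3 (not isolated)
Conditions: (COCl)2, cat. DMF, CH2Cl2, 0 °C to rt; then 2, PdCl2(PPh3)2 (2 mol %), 1,2-dichloroethane, 50 °C
Reagents that add atoms: none
Why: Acid chloride formation and Stille acylation of the alkynylstannane should give the ynone under base-free conditions that leave the methyl ester and the non-epimerisable C9 centre untouched.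

Step 2
Reactants: 4 methyl (3R)-3-methyl-5-oxooct-6-ynoate
Product: 5 methyl (3R,5S)-5-hydroxy-3-methyloct-6-ynoate
Conditions: Ru[(S,S)-TsDPEN](p-cymene) (1 mol %), i-PrOH, rt
Reagents that add atoms: none
Why: Noyori asymmetric transfer hydrogenation of an alkynyl ketone, with the alkyne as the π-group recognised by the catalyst, should set C11 (chain C5) as S under catalyst control regardless of the remote C9 centre.

Step 3
Reactants: 5 methyl (3R,5S)-5-hydroxy-3-methyloct-6-ynoate
Product: 6 methyl (3R,5S)-5-[(tert-butyldimethylsilyl)oxy]-3-methyloct-6-ynoate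
Conditions: TBSCl, imidazole, DMF, 0 °C to rt (crude 5 used at once)
Reagents that add atoms: tert-butyldimethylsilyl chloride, CC(C)(C)[Si](C)(C)Cl
Why: Silylation of the secondary propargylic alcohol is run directly on crude 5 so that δ-lactonisation cannot compete.

Step 4
Reactants: 6 methyl (3R,5S)-5-[(tert-butyldimethylsilyl)oxy]-3-methyloct-6-ynoate
Product: 8 methyl (3R,5S,6E)-5-[(tert-butyldimethylsilyl)oxy]-7-iodo-3-methyloct-6-enoate, via alkenylzirconocene chloride 7 (not isolated)
Conditions: Cp2Zr(H)Cl, THF, rt; then I2, 0 °C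
Reagents that add atoms: iodine, II
Why: syn-Hydrozirconation should place zirconium on the methyl-bearing alkyne carbon, away from the silyloxy-branched carbon, and iodinolysis with retention should give the (E)-iodoalkene (hydrozirconation–iodination).

Step 5
Reactants: 9 methacrolein; 10 ethynyltrimethylsilane
Product: 12 (3S)-4-methyl-1-(trimethylsilyl)pent-4-en-1-yn-3-ol, via alkynylzinc 11 (not isolated)
Conditions: Me2Zn, (R,R)-ProPhenol (10 mol %), Ph3P=O (20 mol %), toluene, 4 °C; aq NH4Cl
Reagents that add atoms: none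
Why: Zn–ProPhenol-catalysed enantioselective alkynylation of an α-branched enal should set the C5 carbinol centre under ligand control.

Step 6
Reactants: 12 (3S)-4-methyl-1-(trimethylsilyl)pent-4-en-1-yn-3-ol
Product: 14 (3S)-3-[(tert-butyldiphenylsilyl)oxy]-4-methylpent-4-en-1-yne, via silyl ether 13 (not isolated)
Conditions: TBDPSCl, imidazole, DMF, rt; then K2CO3, MeOH, rt
Reagents that add atoms: tert-butyldiphenylsilyl chloride, CC(C)(C)[Si](Cl)(c1ccccc1)c1ccccc1
Why: O-Silylation with a group that has no abstractable hydrogen near C6 and outlasts the later TBS cleavage, then base-catalysed methanolysis of the C–SiMe3 bond, which leaves the O-silyl ether intact.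

Step 7
Reactants: 8 methyl (3R,5S,6E)-5-[(tert-butyldimethylsilyl)oxy]-7-iodo-3-methyloct-6-enoate; 14 (3S)-3-[(tert-butyldiphenylsilyl)oxy]-4-methylpent-4-en-1-yne
Product: 15 methyl (3R,5S,6E,10S)-5-[(tert-butyldimethylsilyl)oxy]-10-[(tert-butyldiphenylsilyl)oxy]-3,7,11-trimethyldodeca-6,11-dien-8-ynoate
Conditions: PdCl2(PPh3)2 (5 mol %), CuI (10 mol %), Et3N, THF, rt
Reagents that add atoms: none
Why: Sonogashira coupling of the alkenyl iodide with the terminal alkyne should proceed with retention of the (E)-geometry and join all fifteen skeletal carbons.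

Step 8
Reactants: 15 the dienyne ester
Product: 16 methyl (3R,5S,6E,8Z,10R)-5-[(tert-butyldimethylsilyl)oxy]-10-[(tert-butyldiphenylsilyl)oxy]-3,7,11-trimethyldodeca-6,8,11-trienoate
Conditions: Zn(Cu/Ag), MeOH/H2O, 45 °C
Reagents that add atoms: none
Why: Activated zinc (Boland reduction) should reduce only the conjugated triple bond by syn hydrogen delivery to the (8Z)-alkene and leave the isolated 1,1-disubstituted alkene untouched.

Step 9
Reactants: 16 the (6E,8Z)-trienoate
Product: 17 (3R,5S,6E,8Z,10R)-5-[(tert-butyldimethylsilyl)oxy]-10-[(tert-butyldiphenylsilyl)oxy]-3,7,11-trimethyldodeca-6,8,11-trienoic acid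
Conditions: LiOH, THF/MeOH/H2O, rt; then dilute HCl to pH 4, 0 °C
Reagents that add atoms: lithium hydroxide, [Li+].[OH-]
Why: Saponification of the unhindered methyl ester, to which the silyl ethers and the diene are stable.

Step 10
Reactants: 17 the trienoic acid
Product: 20 4-[(tert-butyldimethylsilyl)oxy]-7-[(1Z,3R)-3-[(tert-butyldiphenylsilyl)oxy]-4-methylpenta-1,4-dien-1-yl]-2,7-dimethylbicyclo[3.1.1]heptan-6-one (skeleton C9 R, C11 S; 2-methyl and 4-silyloxy on the face of the C6 carbonyl bridge; 7-methyl syn and dienyl chain anti to the C2–C4 bridge), via acid chloride 18 (not isolated), via ketene 19 (not isolated)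
Conditions: 1-chloro-N,N,2-trimethylprop-1-en-1-amine, CH2Cl2, 0 °C to rt; then syringe-pump addition to Et3N, toluene, 90 °C, 0.005 M
Reagents that add atoms: none
Why: Loss of HCl from 18 gives alkylketene 19, whose electrophilic carbonyl carbon (C7) bonds to the less substituted diene terminus C1 while positive charge builds at the tertiary, allylic C2, after which the ketene α-carbon C8 closes onto C2 in an asynchronous thermal [2+2] cycloaddition. The closest known reaction types are the intramolecular ketene–alkene cycloaddition of 5-alkenylketenes with a more substituted distal alkene carbon, which gives bicyclo[3.1.1]heptan-6-ones, and the [2+2] addition of ketenes to one double bond of a 1,3-diene. The six-membered ring closes by the C7–C1 bond across the three-atom tether C9–C10–C11 and the four-membered ring by the C8–C2 bond, so the bridged (crossed) rather than the fused bicycle should form. C2 is set by suprafacial addition to the (E)-alkene (the methyl cis to the tether ends syn to the C9–C11 bridge, the dienyl chain anti), and the facial sense that fixes C1 and C8 is set by C11 (allylic 1,3-strain with the C2 methyl turns the silyloxy group away from the forming C2 bridge) and by C9 (methyl away from the same bridge), two elements that reinforce each other. The step needs [2+2] over [4+2] periselectivity, which the (Z)-C3=C4 alkene secures by disfavouring the s-cis diene, and it needs cyclisation to outrun ketene dimerisation and lactonisation of the δ-silyloxy acid chloride, which slow addition to hot base at high dilution is meant to secure.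

Step 11
Reactants: 20 the bicyclic cyclobutanone
Product: 21 N-tosylhydrazone of 20 at the cyclobutanone carbon C7
Conditions: TsNHNH2, THF, 4 Å MS, 40 °C
Reagents that add atoms: p-toluenesulfonyl hydrazide, Cc1ccc(cc1)S(=O)(=O)NN
Why: Condensation of the strained, non-enolisable cyclobutanone with tosylhydrazide should give the hydrazone, and either C=N geometry serves.

Step 12
Reactants: 21 the tosylhydrazone
Product: 24 5-[(tert-butyldiphenylsilyl)oxy]-11-[(tert-butyldimethylsilyl)oxy]-2,6,6,9-tetramethyltricyclo[5.4.0.0^2,8]undec-3-ene (ring stereocentres and C5 as in 34; 11S), via cyclised tosylhydrazide 22 (not isolated), via alkyldiazene 23 (not isolated)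
Conditions: Fe(acac)3 (30 mol %), PhSiH3, EtOH/THF, 40 °C; then MeOH, 65 °C
Reagents that add atoms: none
Why: Proposed new method: iron-hydride hydrogen-atom transfer to the 1,1-disubstituted alkene should give the tertiary C6 radical, which adds to C7 of the strained cyclobutanone hydrazone from the anti face where the (Z)-alkenyl chain on C2 holds it, and the adduct then loses p-toluenesulfinate and N2 so that hydrogen ends on the only face of C7 the new ring allows; the closest known reaction type is the Fe(acac)3/PhSiH3 reductive coupling of alkenes with sulfonylhydrazones (alkene hydromethylation with formaldehyde hydrazones; intramolecular alkene–hydrazone closures to five- and six-membered rings), here extended to a seven-membered ring on a ketone-derived hydrazone.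

Step 13
Reactants: 24 the tricyclic bis-silyl ether
Product: 25 5-[(tert-butyldiphenylsilyl)oxy]-2,6,6,9-tetramethyltricyclo[5.4.0.0^2,8]undec-3-en-11-ol (11S; other centres as in 34)
Conditions: HF·pyridine, pyridine, THF, 0 °C
Reagents that add atoms: none
Why: Acidic fluoride should cleave the unhindered secondary TBS ether at C11 much faster than the TBDPS ether at C5, which sits next to the quaternary C6 (selective desilylation).

Step 14
Reactants: 25 the C11 alcohol
Product: 26 5-[(tert-butyldiphenylsilyl)oxy]-2,6,6,9-tetramethyltricyclo[5.4.0.0^2,8]undec-3-en-11-one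
Conditions: Dess–Martin periodinane, NaHCO3, CH2Cl2, rt
Reagents that add atoms: none
Why: Dess–Martin oxidation of the only free hydroxyl gives the C11 ketone, whose α-carbon C1 is a bridgehead and cannot epimerise.

Step 15
Reactants: 26 the C11 ketone
Product: 27 5-hydroxy-2,6,6,9-tetramethyltricyclo[5.4.0.0^2,8]undec-3-en-11-one (C5 as in 34)
Conditions: TBAF, AcOH, THF, 50 °C
Reagents that add atoms: none
Why: Buffered fluoride desilylation should free the hindered allylic C5 hydroxyl without base-induced reactions at the ketone.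

Step 16
Reactants: 27 the allylic alcohol; 28 angelic acid
Product: 30 5-O-angelate of 27, via mixed anhydride 29 (not isolated)
Conditions: 2,4,6-trichlorobenzoyl chloride, Et3N, toluene, rt; then 27, toluene, 80 °C
Reagents that add atoms: none
Why: Acylation with the preformed angelic 2,4,6-trichlorobenzoic mixed anhydride without DMAP (Yamaguchi-type esterification) should esterify the hindered alcohol while avoiding Z-to-E isomerisation to the tiglate.

Step 17
Reactants: 30 the allylic angelate
Product: 31 3,4-dihydroxy-2,6,6,9-tetramethyl-11-oxotricyclo[5.4.0.0^2,8]undecan-5-yl angelate (all centres as in 34)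
Conditions: OsO4 (5 mol %), NMO, acetone/H2O, 0 °C to rt
Reagents that add atoms: N-methylmorpholine N-oxide, C[N+]1([O-])CCOCC1; water, O
Why: In this Upjohn dihydroxylation, osmium tetroxide should add to the ring alkene from the face anti to the allylic C5 acyloxy group, giving the 3,4-cis-diol trans to C5–O, and should prefer the isolated cis-alkene over the electron-poor trisubstituted angelate alkene.

Step 18
Reactants: 31 the diol angelate; 32 (R)-2-methylbutanoic acid
Product: 34 CNP0206299.1, (1R,2R,3S,4S,5S,7S,8S,9R)-3-hydroxy-2,6,6,9-tetramethyl-4-{[(2R)-2-methylbutanoyl]oxy}-11-oxotricyclo[5.4.0.0^2,8]undecan-5-yl (2Z)-2-methylbut-2-enoate, via O-acylisourea 33 (not isolated)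
Conditions: DCC, DMAP (10 mol %), CH2Cl2, −20 to 0 °C
Reagents that add atoms: none
Why: In this Steglich esterification the C4 hydroxyl, flanked by two CH carbons, should be acylated in preference to the C3 hydroxyl next to the quaternary C2, and the mild conditions should not racemise the α-centre of the acid.

## Compound list

1 | methyl hydrogen (R)-3-methylglutarate [(3R)-5-methoxy-3-methyl-5-oxopentanoic acid] | COC(=O)C[C@H](C)CC(=O)O | starting material
2 | tributyl(prop-1-yn-1-yl)stannane | CC#C[Sn](CCCC)(CCCC)CCCC | starting material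
3 | methyl (3S)-5-chloro-3-methyl-5-oxopentanoate (acid chloride of 1, not isolated) | COC(=O)C[C@H](C)CC(=O)Cl | intermediate
4 | methyl (3R)-3-methyl-5-oxooct-6-ynoate | COC(=O)C[C@H](C)CC(=O)C#CC | intermediate
5 | methyl (3R,5S)-5-hydroxy-3-methyloct-6-ynoate | COC(=O)C[C@H](C)C[C@H](O)C#CC | intermediate
6 | methyl (3R,5S)-5-[(tert-butyldimethylsilyl)oxy]-3-methyloct-6-ynoate | COC(=O)C[C@H](C)C[C@H](O[Si](C)(C)C(C)(C)C)C#CC | intermediate
7 | (E)-alkenylzirconocene chloride from 6, Zr on chain C7 (not isolated) | COC(=O)C[C@H](C)C[C@H](O[Si](C)(C)C(C)(C)C)/C=C(\C)[Zr](Cl)(C1C=CC=C1)C1C=CC=C1 | intermediate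
8 | methyl (3R,5S,6E)-5-[(tert-butyldimethylsilyl)oxy]-7-iodo-3-methyloct-6-enoate | COC(=O)C[C@H](C)C[C@H](O[Si](C)(C)C(C)(C)C)/C=C(\C)I | intermediate
9 | methacrolein (2-methylprop-2-enal) | CC(=C)C=O | starting material
10 | ethynyltrimethylsilane | C#C[Si](C)(C)C | starting material
11 | methyl[(trimethylsilyl)ethynyl]zinc (not isolated) | C[Zn]C#C[Si](C)(C)C | intermediate
12 | (3S)-4-methyl-1-(trimethylsilyl)pent-4-en-1-yn-3-ol | C[Si](C)(C)C#C[C@@H](O)C(C)=C | intermediate
13 | (3S)-3-[(tert-butyldiphenylsilyl)oxy]-4-methyl-1-(trimethylsilyl)pent-4-en-1-yne (not isolated) | C[Si](C)(C)C#C[C@@H](O[Si](c1ccccc1)(c1ccccc1)C(C)(C)C)C(C)=C | intermediate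
14 | (3S)-3-[(tert-butyldiphenylsilyl)oxy]-4-methylpent-4-en-1-yne | C#C[C@@H](O[Si](c1ccccc1)(c1ccccc1)C(C)(C)C)C(C)=C | intermediate
15 | methyl (3R,5S,6E,10S)-5-[(tert-butyldimethylsilyl)oxy]-10-[(tert-butyldiphenylsilyl)oxy]-3,7,11-trimethyldodeca-6,11-dien-8-ynoate | COC(=O)C[C@H](C)C[C@H](O[Si](C)(C)C(C)(C)C)/C=C(\C)C#C[C@@H](O[Si](c1ccccc1)(c1ccccc1)C(C)(C)C)C(C)=C | intermediate
16 | methyl (3R,5S,6E,8Z,10R)-5-[(tert-butyldimethylsilyl)oxy]-10-[(tert-butyldiphenylsilyl)oxy]-3,7,11-trimethyldodeca-6,8,11-trienoate | COC(=O)C[C@H](C)C[C@H](O[Si](C)(C)C(C)(C)C)/C=C(\C)/C=C\[C@@H](O[Si](c1ccccc1)(c1ccccc1)C(C)(C)C)C(C)=C | intermediate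
17 | (3R,5S,6E,8Z,10R)-5-[(tert-butyldimethylsilyl)oxy]-10-[(tert-butyldiphenylsilyl)oxy]-3,7,11-trimethyldodeca-6,8,11-trienoic acid | OC(=O)C[C@H](C)C[C@H](O[Si](C)(C)C(C)(C)C)/C=C(\C)/C=C\[C@@H](O[Si](c1ccccc1)(c1ccccc1)C(C)(C)C)C(C)=C | intermediate
18 | acid chloride of 17 (not isolated) | ClC(=O)C[C@H](C)C[C@H](O[Si](C)(C)C(C)(C)C)/C=C(\C)/C=C\[C@@H](O[Si](c1ccccc1)(c1ccccc1)C(C)(C)C)C(C)=C | intermediate
19 | alkylketene from 18 by loss of HCl (not isolated) | O=C=C[C@H](C)C[C@H](O[Si](C)(C)C(C)(C)C)/C=C(\C)/C=C\[C@@H](O[Si](c1ccccc1)(c1ccccc1)C(C)(C)C)C(C)=C | intermediate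
20 | 4-[(tert-butyldimethylsilyl)oxy]-7-[(1Z,3R)-3-[(tert-butyldiphenylsilyl)oxy]-4-methylpenta-1,4-dien-1-yl]-2,7-dimethylbicyclo[3.1.1]heptan-6-one (2-Me and 4-OTBS on the carbonyl-bridge face, 7-Me syn to the C2–C4 bridge) | C=C(C)[C@H](O[Si](c1ccccc1)(c1ccccc1)C(C)(C)C)/C=C\[C@]2(C)[C@@H]3C(=O)[C@H]2[C@@H](O[Si](C)(C)C(C)(C)C)C[C@H]3C | intermediate
21 | N-tosylhydrazone of 20 | C=C(C)[C@H](O[Si](c1ccccc1)(c1ccccc1)C(C)(C)C)/C=C\[C@]2(C)[C@@H]3C(=NNS(=O)(=O)c4ccc(C)cc4)[C@H]2[C@@H](O[Si](C)(C)C(C)(C)C)C[C@H]3C | intermediate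
22 | cyclised tricyclic C7 N′-tosylhydrazide (not isolated) | CC(C)(C)[Si](c1ccccc1)(c1ccccc1)O[C@@H]2C=C[C@]3(C)[C@@H]4[C@@](NNS(=O)(=O)c5ccc(C)cc5)([C@H]3[C@@H](O[Si](C)(C)C(C)(C)C)C[C@H]4C)C2(C)C | intermediate
23 | tricyclic C7 alkyldiazene (not isolated) | CC(C)(C)[Si](c1ccccc1)(c1ccccc1)O[C@@H]2C=C[C@]3(C)[C@@H]4[C@@](N=N)([C@H]3[C@@H](O[Si](C)(C)C(C)(C)C)C[C@H]4C)C2(C)C | intermediate
24 | 5-[(tert-butyldiphenylsilyl)oxy]-11-[(tert-butyldimethylsilyl)oxy]-2,6,6,9-tetramethyltricyclo[5.4.0.0^2,8]undec-3-ene | CC(C)(C)[Si](c1ccccc1)(c1ccccc1)O[C@@H]2C=C[C@]3(C)[C@@H]4[C@@H]([C@H]3[C@@H](O[Si](C)(C)C(C)(C)C)C[C@H]4C)C2(C)C | intermediate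
25 | 5-[(tert-butyldiphenylsilyl)oxy]-2,6,6,9-tetramethyltricyclo[5.4.0.0^2,8]undec-3-en-11-ol | CC(C)(C)[Si](c1ccccc1)(c1ccccc1)O[C@@H]2C=C[C@]3(C)[C@@H]4[C@@H]([C@H]3[C@@H](O)C[C@H]4C)C2(C)C | intermediate
26 | 5-[(tert-butyldiphenylsilyl)oxy]-2,6,6,9-tetramethyltricyclo[5.4.0.0^2,8]undec-3-en-11-one | CC(C)(C)[Si](c1ccccc1)(c1ccccc1)O[C@@H]2C=C[C@]3(C)[C@@H]4[C@@H]([C@H]3C(=O)C[C@H]4C)C2(C)C | intermediate
27 | 5-hydroxy-2,6,6,9-tetramethyltricyclo[5.4.0.0^2,8]undec-3-en-11-one | O[C@@H]1C=C[C@]2(C)[C@@H]3[C@@H]([C@H]2C(=O)C[C@H]3C)C1(C)C | intermediate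
28 | angelic acid [(2Z)-2-methylbut-2-enoic acid] | C/C=C(/C)C(=O)O | starting material
29 | angelic 2,4,6-trichlorobenzoic anhydride (not isolated) | C/C=C(/C)C(=O)OC(=O)c1c(Cl)cc(Cl)cc1Cl | intermediate
30 | 2,6,6,9-tetramethyl-11-oxotricyclo[5.4.0.0^2,8]undec-3-en-5-yl angelate | C/C=C(/C)C(=O)O[C@@H]1C=C[C@]2(C)[C@@H]3[C@@H]([C@H]2C(=O)C[C@H]3C)C1(C)C | intermediate
31 | 3,4-dihydroxy-2,6,6,9-tetramethyl-11-oxotricyclo[5.4.0.0^2,8]undecan-5-yl angelate | C/C=C(/C)C(=O)O[C@@H]1[C@@H](O)[C@@H](O)[C@]2(C)[C@@H]3[C@@H]([C@H]2C(=O)C[C@H]3C)C1(C)C | intermediate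
32 | (R)-2-methylbutanoic acid | CC[C@@H](C)C(=O)O | starting material
33 | O-[(2R)-2-methylbutanoyl]-N,N′-dicyclohexylisourea (not isolated) | CC[C@@H](C)C(=O)OC(=NC1CCCCC1)NC1CCCCC1 | intermediate
34 | CNP0206299.1, (1R,2R,3S,4S,5S,7S,8S,9R)-3-hydroxy-2,6,6,9-tetramethyl-4-{[(2R)-2-methylbutanoyl]oxy}-11-oxotricyclo[5.4.0.0^2,8]undecan-5-yl (2Z)-2-methylbut-2-enoate | C/C=C(/C)C(=O)O[C@@H]1[C@@H](OC(=O)[C@H](C)CC)[C@@H](O)[C@]2(C)[C@@H]3[C@@H]([C@H]2C(=O)C[C@H]3C)C1(C)C | target

## Step count and risks

Total step count: 18. Longest linear sequence: 16 (steps 1–4 and 7–18); steps 5–6 form the second branch.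

Steps most likely to fail:

1. Step 12 (Proposed new method). The C6 radical may be reduced by a second hydrogen-atom transfer before it reaches C7, may undergo a 1,2-vinyl shift through the cyclopropylcarbinyl radical, or the congested adduct may fail to expel sulfinate and N2. The fallback sets out from cyclobutanone 20 and uses the ketone itself as acceptor in the known Fe(acac)3/PhSiH3 hydrogen-atom-transfer ketone–olefin cyclisation (EtOH/ethylene glycol, 60 °C), which would give the tricyclic C7 tertiary cyclobutanol F1 with the hydroxyl on the bridge face. Acylation with methyl chlorooxoacetate and DMAP would give the tertiary methyl oxalate F2. Radical deoxygenation with Bu3SnH/AIBN in toluene at 110 °C would deliver hydrogen to the only open face of C7 and return to 24.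

2. Step 10. Ketene dimerisation or lactonisation of the activated δ-silyloxy acid may outrun the cycloaddition, or the facial preference may be weaker than argued. The fallback sets out from ester 16: aminolysis with Me2AlNMe2 would give the N,N-dimethylamide F3. Activation with Tf2O and 2,6-di-tert-butyl-4-methylpyridine in 1,2-dichloroethane at 80 °C would generate the far more electrophilic keteniminium ion, whose intramolecular keteniminium–olefin [2+2] would give the cyclobutaniminium triflate F4. Aqueous NaHCO3 hydrolysis would return to 20.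

3. Step 17. Osmylation of the angelate double bond may compete, or the facial bias from the allylic ester may be insufficient. The fallback sets out from allylic alcohol 27: dihydroxylation of the free alcohol (OsO4/NMO, anti to the hydroxyl) would give the 3,4,5-triol F5. 2,2-Dimethoxypropane/PPTS would protect the cis-3,4-diol as the acetonide F6. Angeloylation of the remaining C5 hydroxyl as in step 16 would give the acetonide angelate F7. Aqueous acetic acid would remove the acetonide and return to 31.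

## Further compounds

F1 | step 12 | 5-[(tert-butyldiphenylsilyl)oxy]-11-[(tert-butyldimethylsilyl)oxy]-2,6,6,9-tetramethyltricyclo[5.4.0.0^2,8]undec-3-en-7-ol | CC(C)(C)[Si](c1ccccc1)(c1ccccc1)O[C@@H]2C=C[C@]3(C)[C@@H]4[C@@](O)([C@H]3[C@@H](O[Si](C)(C)C(C)(C)C)C[C@H]4C)C2(C)C
F2 | step 12 | methyl oxalate of F1 at the C7 oxygen | CC(C)(C)[Si](c1ccccc1)(c1ccccc1)O[C@@H]2C=C[C@]3(C)[C@@H]4[C@@](OC(=O)C(=O)OC)([C@H]3[C@@H](O[Si](C)(C)C(C)(C)C)C[C@H]4C)C2(C)C
F3 | step 10 | (3R,5S,6E,8Z,10R)-5-[(tert-butyldimethylsilyl)oxy]-10-[(tert-butyldiphenylsilyl)oxy]-N,N,3,7,11-pentamethyldodeca-6,8,11-trienamide | CN(C)C(=O)C[C@H](C)C[C@H](O[Si](C)(C)C(C)(C)C)/C=C(\C)/C=C\[C@@H](O[Si](c1ccccc1)(c1ccccc1)C(C)(C)C)C(C)=C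
F4 | step 10 | N,N-dimethyl cyclobutaniminium triflate corresponding to 20 | C=C(C)[C@H](O[Si](c1ccccc1)(c1ccccc1)C(C)(C)C)/C=C\[C@]2(C)[C@@H]3C(=[N+](C)C)[C@H]2[C@@H](O[Si](C)(C)C(C)(C)C)C[C@H]3C.[O-]S(=O)(=O)C(F)(F)F
F5 | step 17 | 3,4,5-trihydroxy-2,6,6,9-tetramethyltricyclo[5.4.0.0^2,8]undecan-11-one (centres as in 34) | O[C@@H]1[C@@H](O)[C@@H](O)[C@]2(C)[C@@H]3[C@@H]([C@H]2C(=O)C[C@H]3C)C1(C)C
F6 | step 17 | 3,4-O-isopropylidene derivative of F5 | O[C@@H]1[C@H]2OC(C)(C)O[C@H]2[C@]3(C)[C@@H]4[C@@H]([C@H]3C(=O)C[C@H]4C)C1(C)C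
F7 | step 17 | 5-O-angelate of F6 | C/C=C(/C)C(=O)O[C@@H]1[C@H]2OC(C)(C)O[C@H]2[C@]3(C)[C@@H]4[C@@H]([C@H]3C(=O)C[C@H]4C)C1(C)C
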